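## Retrosynthetic overview
1. Disconnect the allylic C–S bond (Pd-catalysed sulfinate allylation). This leaves an allylic acetate and 2-guanidinoethanesulfinate, which comes from hypotaurine.
2. Make the ring C1(Me)=C2 alkene last on the ring: enol triflate from the ketone, then Fe-catalysed methylation.
3. Disconnect the quaternary C6–C9 bond at a regio-defined tetrasubstituted Li enolate and a primary iodide. The enolate comes from cathodic reduction of a tertiary α-bromoketone, and the adjacent CHMe (from (R)-pulegone) directs the chain trans to it.
4. The E,E-iodide comes from farnesyl acetate by terminal-alkene cleavage and decarboxylative iodination, which removes one carbon.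
5. There is no ring-forming step. The only ring is the pulegone carbocycle, and C5 (target numbering) is never touched.

Assumptions:
- (E,E)-Farnesyl acetate is commercial.
- The acetate survives the short, cold K2CO3/MeOH and Fe/MeMgBr steps.
- In the tertiary bromination, the C2 bromide is the major regioisomer and is separable.
- The target is isolated as its guanidinium acetate and liberated to the free base by ion exchange.

## Route

**Step 1**
Reactants: 1, (2E,6E)-farnesyl acetate
Product: 2, (2E,6E)-10-bromo-11-hydroxy-10,11-dihydrofarnesyl acetate
Conditions: NBS (1.0 equiv), THF/H2O (3:1), 0 °C, 30 min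
Reagents that add atoms: NBS, O=C1CCC(=O)N1Br (gives Br); H2O, O (gives OH)
Why: NBS/H2O gives Markovnikov bromohydrin formation selectively at the most accessible terminal trisubstituted alkene; the two inner alkenes are untouched.

**Step 2**
Reactants: 2
Product: 3, (2E,6E)-10,11-epoxyfarnesyl acetate
Conditions: K2CO3 (1 equiv), MeOH, 0 °C, 20 min
Reagents that add atoms: none
Why: Intramolecular Williamson closure of the bromohydrin (epoxide formation); the short, cold exposure keeps the acetate.

**Step 3**
Reactants: 3
Product: 4, (2E,6E)-9-formyl-nor-farnesyl acetate, i.e. (2E,6E)-3,7-dimethyl-10-oxodeca-2,6-dienyl acetate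
Conditions: H5IO6, THF/H2O, 0 °C → rt, 1 h
Reagents that add atoms: none
Why: Acid-mediated epoxide hydrolysis to the diol, then periodate glycol cleavage (Malaprade), releases acetone and leaves the C10 aldehyde; the inner E-alkenes are retained.

**Step 4**
Reactants: 4
Product: 5, the corresponding carboxylic acid, (2E,6E)-10-acetoxy-4,8-dimethyldeca-... i.e. (4E,8E)-10-acetoxy-4,8-dimethyldeca-4,8-dienoic acid
Conditions: NaClO2, NaH2PO4, 2-methyl-2-butene, t-BuOH/H2O, rt
Reagents that add atoms: NaClO2, [Na+].[O-]Cl=O (gives O)
Why: Pinnick oxidation; 2-methyl-2-butene scavenges HOCl so the trisubstituted alkenes survive.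

**Step 5**
Reactants: 5
Product: 6, (2E,6E)-9-iodo-3,7-dimethylnona-2,6-dien-1-yl acetate
Conditions: (COCl)2, cat. DMF, CH2Cl2; then sodium 2-thiopyridone N-oxide, DMAP (cat.), CHI3 (5 equiv), visible light (tungsten lamp), 0 °C
Reagents that add atoms: iodoform, IC(I)I (gives I)
Why: Barton decarboxylative iodination. The thiohydroxamate ester fragments photochemically and loses CO2, giving a primary radical that abstracts I from CHI3; this deletes C10 so C9 becomes the attachment carbon.

**Step 6**
Reactants: 7, (R)-(+)-pulegone
Product: 8, (5R)-2-isopropylidene-5,6-dimethylcyclohexan-1-one (C6 epimer mixture)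
Conditions: LDA, THF, −78 °C; then MeI, −78 °C → 0 °C
Reagents that add atoms: MeI, CI (gives CH3)
Why: Kinetic deprotonation occurs only at the α′-CH2 (C6, since C2 has no H), so enolate methylation is regiospecific; the C6 epimer ratio is irrelevant because C6 is re-enolised later.

**Step 7**
Reactants: 8
Product: 9, (3R)-2,3-dimethylcyclohexan-1-one (C2 epimer mixture)
Conditions: 2 M aq. H2SO4, 100 °C, 12 h, acetone distilled off
Reagents that add atoms: none
Why: Acid hydration of the isopropylidene enone and retro-aldol loss of acetone; this is the classic pulegone-to-3-methylcyclohexanone cleavage. It is done now, on a small acid-stable substrate, before the polyene is introduced. C3 (= target C5) is not enolisable, so it is untouched.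

**Step 8**
Reactants: 9
Product: 10, (3R)-2-bromo-2,3-dimethylcyclohexan-1-one (C2 epimer mixture)
Conditions: Br2, Et2O, cat. HBr, 0 °C
Reagents that add atoms: Br2, BrBr (gives Br)
Why: HBr-autocatalysed enolisation goes toward the more substituted enol, so bromination is α at the tertiary carbon. The C2 configuration is irrelevant because the next step destroys it.

**Step 9**
Reactants: 10 (2.5 equiv) and 6 (1 equiv)
Product: 11, (2S,3R)-2,3-dimethyl-2-[(3E,7E)-9-acetoxy-4,8-dimethylnona-3,7-dienyl]cyclohexan-1-one
Conditions: constant-potential electrolysis (−1.5 V vs Ag/Ag+), RVC cathode, Pt anode, divided cell, 0.1 M LiClO4, THF/DMPU (4:1), 0 °C → rt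
Reagents that add atoms: none (both substrates are numbered reactants; electrons only)
Why: Proposed new method: cathodic two-electron reduction of the tertiary α-bromoketone (about −1.1 V, well positive of R–I, about −2 V) cleanly gives the tetrasubstituted lithium enolate with no regiochemical ambiguity. In Li+/DMPU this enolate is alkylated in situ by the primary iodide (SN2) to form the quaternary centre. Allylic (A1,2) strain between the 2-Me and 3-Me forces the 3-Me pseudo-axial, so axial alkylation occurs anti to it and the chain ends up trans to the C3 methyl, giving the (2S) centre. The closest known reactions are SmI2-mediated reductive alkylation of α-haloketones and Stork reductive enolate alkylation.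

**Step 10**
Reactants: 11
Product: 12, enol triflate of 11
Conditions: KHMDS (1.1 equiv), THF, −78 °C, 30 min; then PhNTf2, −78 °C → 0 °C
Reagents that add atoms: PhNTf2, O=S(=O)(N(c1ccccc1)S(=O)(=O)C(F)(F)F)C(F)(F)F (gives CF3SO2)
Why: The ketone has only one enolisable α-CH2 (the other α-carbon is quaternary), so O-triflation of the kinetic enolate is regiospecific and places the alkene at C1=C2 (target numbering).

**Step 11**
Reactants: 12
Product: 13, the target ring and chain as its allylic acetate, (2E,6E)-9-[(1S,2R)-1,2,6-trimethylcyclohex-5-en-1-yl]... i.e. (2E,6E)-3,7-dimethyl-9-[(1S,2R)-1,2,6-trimethylcyclohex-6-enyl]nona-2,6-dien-1-yl acetate (the ring is 1,5,6-trimethylcyclohexene carrying the chain on C6)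
Conditions: MeMgBr (1.5 equiv), Fe(acac)3 (5 mol%), THF/NMP, 0 °C, 10 min
Reagents that add atoms: MeMgBr, C[Mg]Br (gives CH3)
Why: Iron-catalysed Kumada coupling of an enol triflate with MeMgBr; it is fast at 0 °C, so the acetate and the two E-alkenes survive, and no stereocentre is touched.

**Step 12**
Reactants: 14, hypotaurine (2-aminoethanesulfinic acid)
Product: 15, 2-guanidinoethanesulfinate (zwitterion)
Conditions: 1H-pyrazole-1-carboxamidine·HCl (1.1 equiv), DIPEA, H2O/DMF, rt, N2, 12 h
Reagents that add atoms: 1H-pyrazole-1-carboxamidine hydrochloride, NC(=N)n1cccn1.Cl (gives the C(=N)N unit)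
Why: Bernatowicz guanylation of the primary amine; the sulfinate is unaffected.

**Step 13**
Reactants: 13 and 15
Product: 16, Agelasidine C
Conditions: Pd(PPh3)4 (5 mol%), DMF/H2O (4:1), 50 °C, 6 h
Reagents that add atoms: none
Why: Tsuji–Trost allylic sulfonylation. The S-nucleophile attacks the less hindered primary terminus of the π-allyl, so the linear (E) allylic sulfone forms; the guanidinium stays protonated and non-nucleophilic.

## Compound list
1 | (2E,6E)-farnesyl acetate | CC(=O)OC/C=C(\C)CC/C=C(\C)CCC=C(C)C | starting material
2 | 10-bromo-11-hydroxy farnesyl acetate | CC(=O)OC/C=C(\C)CC/C=C(\C)CCC(Br)C(C)(C)O | intermediate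
3 | 10,11-epoxyfarnesyl acetate | CC(=O)OC/C=C(\C)CC/C=C(\C)CCC1OC1(C)C | intermediate
4 | C10 aldehyde | CC(=O)OC/C=C(\C)CC/C=C(\C)CCC=O | intermediate
5 | C10 carboxylic acid | CC(=O)OC/C=C(\C)CC/C=C(\C)CCC(=O)O | intermediate
6 | 9-iodo-3,7-dimethylnona-2,6-dienyl acetate | CC(=O)OC/C=C(\C)CC/C=C(\C)CCI | intermediate
7 | (R)-(+)-pulegone | C[C@@H]1CCC(=C(C)C)C(=O)C1 | starting material
8 | (5R)-2-isopropylidene-5,6-dimethylcyclohexanone | C[C@@H]1CCC(=C(C)C)C(=O)C1C | intermediate
9 | (3R)-2,3-dimethylcyclohexanone | C[C@@H]1CCCC(=O)C1C | intermediate
10 | (3R)-2-bromo-2,3-dimethylcyclohexanone | C[C@@H]1CCCC(=O)C1(C)Br | intermediate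
11 | quaternary ketone | O=C1CCC[C@@H](C)[C@]1(C)CC/C(C)=C/CC/C(C)=C/COC(C)=O | intermediate
12 | enol triflate | FC(F)(F)S(=O)(=O)OC1=CCC[C@@H](C)[C@]1(C)CC/C(C)=C/CC/C(C)=C/COC(C)=O | intermediate
13 | allylic acetate of the target skeleton | CC1=CCC[C@@H](C)[C@]1(C)CC/C(C)=C/CC/C(C)=C/COC(C)=O | intermediate
14 | hypotaurine | NCCS(=O)O | starting material
15 | 2-guanidinoethanesulfinate | NC(=[NH2+])NCCS(=O)[O-] | intermediate
16 | Agelasidine C | CC1=CCC[C@@H](C)[C@]1(C)CC/C(C)=C/CC/C(C)=C/CS(=O)(=O)CCN=C(N)N | target

## Totals
Total steps: 13. Longest linear sequence: 9 (steps 1–5, then 9, 10, 11, 13).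

## Three steps most likely to fail
1. **Step 9 (the proposed new step).** Risks are enolate protonation, halogen-transfer cycling between the enolate and the bromoketone, and a sluggish SN2 of the hindered enolate with the iodide.
   - Fallback (known chemistry, different approach): alkylate the lithium dienolate of 8 (LDA, THF/HMPA) with iodide 6 at the α′-carbon, which is regiospecific by design and trans-selective, then remove the isopropylidene by mild retro-aldol (wet Amberlyst-15) and carry on from step 10.
2. **Step 11 (Fe-catalysed methylation).** MeMgBr may attack the allylic acetate, by acylation or SN2′.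
   - Fallback: Wittig methylenation of ketone 11 (Ph3P=CH2), then Co(salen)/PhSiH3 hydrogen-atom-transfer isomerisation of the 1,1-disubstituted alkene into the endocyclic trisubstituted alkene, giving 13 without organometallic exposure of the acetate.
3. **Step 13 (Pd-catalysed sulfinate allylation).** Zwitterion insolubility, S-poisoning of Pd, or re-ionisation of the product sulfone could stall the reaction or erode E-selectivity.
   - Fallback: K2CO3/MeOH removes the acetate, PBr3 converts the allylic alcohol to the allylic bromide, and a plain SN2 with 15 in DMF/H2O gives 16.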